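**Retrosynthetic overview**
1. Target 35 comes from diester 32 by PMB removal, C14 oxidation and desilylation; the C8 ester is put on 8α-alcohol 29 by an esterification that inverts C8.
2. 29 comes from open-chain 26 in one flask: metathesis first closes the 3-(bromomethyl)butenolide (lactone ring, C7=C11), then zinc closes the ten-membered ring at C7–C8 and sets C7 and C8.
3. 26 comes from a C3–C4 B-alkyl Suzuki union of dienyl acetate 14 with iodo dienol 21, then esterification with 2-(bromomethyl)acrylic acid and periodate cleavage.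
4. 14 comes from (Z)-iododiene 9 and (R)-glyceraldehyde acetonide (sets C9; its own stereocentre is later cut out as the C8 aldehyde); 21 comes from asymmetric vinylation of iodoenal 19 (sets C6).
5. Both trisubstituted alkenes come from hydroxyl-directed hydroalumination/iodination of mono-protected but-2-yne-1,4-diol.

Assumption: germacranolide numbering is used (ring C1–C10; lactone O–C6, C7, C11(=C13H2), C12=O; C14 on C10; C15 on C4), α/β refer to the usual drawing with H-7 α, and in every intermediate C2 is cis to C9 across C1=C10 and C3 is cis to C6 across C4=C5.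

**Step 1**
Reactants: 1 but-2-yne-1,4-diol; 2 4-methoxybenzyl chloride
Product: 3 4-[(4-methoxybenzyl)oxy]but-2-yn-1-ol
Conditions: NaH (1 equiv), 1 (3 equiv), n-Bu4NI (cat.), THF/DMF, 0 °C → rt
Reagents that add atoms: 4-methoxybenzyl chloride (COc1ccc(CCl)cc1)
Why: Williamson etherification of the mono-alkoxide of the excess symmetrical diol gives the mono-ether; no stereocentre is formed.

**Step 2**
Reactants: 3 4-[(4-methoxybenzyl)oxy]but-2-yn-1-ol; 4 iodine
Product: 6 (2Z)-3-iodo-4-[(4-methoxybenzyl)oxy]but-2-en-1-ol, via vinylalanate 5 (not isolated)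
Conditions: NaAlH2(OCH2CH2OCH3)2, THF, 0 °C; then I2, −78 °C → 0 °C
Reagents that add atoms: iodine (II)
Why: Hydroxyl-directed trans-hydroalumination puts aluminium on the distal alkyne carbon and iodinolysis with retention gives the Z vinyl iodide with iodine cis to the CH2OH carbon (future C2), so the later C9–C10 bond ends cis to C2.

**Step 3**
Reactants: 6 (2Z)-3-iodo-4-[(4-methoxybenzyl)oxy]but-2-en-1-ol
Product: 7 (2Z)-3-iodo-4-[(4-methoxybenzyl)oxy]but-2-enal
Conditions: MnO2, CH2Cl2, rt, dark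
Reagents that add atoms: none
Why: Allylic oxidation with MnO2 stops at the enal and leaves the vinyl iodide geometry untouched.

**Step 4**
Reactants: 7 (2Z)-3-iodo-4-[(4-methoxybenzyl)oxy]but-2-enal; 8 methyltriphenylphosphonium bromide
Product: 9 1-({[(2Z)-2-iodopenta-2,4-dien-1-yl]oxy}methyl)-4-methoxybenzene
Conditions: 8, KN(SiMe3)2, THF, −78 °C → 0 °C
Reagents that add atoms: methyltriphenylphosphonium bromide (C[P+](c1ccccc1)(c1ccccc1)c1ccccc1.[Br-])
Why: Wittig methylenation turns the aldehyde into the terminal vinyl group whose CH2 becomes C3.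

**Step 5**
Reactants: 9 1-({[(2Z)-2-iodopenta-2,4-dien-1-yl]oxy}methyl)-4-methoxybenzene; 10 (4R)-2,2-dimethyl-1,3-dioxolane-4-carbaldehyde; 11 acetic anhydride
Product: 14 (1S,2Z)-1-[(4R)-2,2-dimethyl-1,3-dioxolan-4-yl]-2-{[(4-methoxybenzyl)oxy]methyl}penta-2,4-dien-1-yl acetate, via dienyllithium 12 (not isolated), via lithium alkoxide 13 (not isolated)
Conditions: t-BuLi (2.1 equiv), Et2O, −78 °C; 10, −78 °C; then Ac2O, −78 °C → 0 °C
Reagents that add atoms: (4R)-2,2-dimethyl-1,3-dioxolane-4-carbaldehyde (O=C[C@H]1COC(C)(C)O1); acetic anhydride (CC(=O)OC(C)=O)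
Why: Iodine–lithium exchange with retention followed by Felkin–Anh (anti) 1,2-addition to the (R)-aldehyde sets C9 as S (expected about 4:1, minor epimer removed by chromatography), and the alkoxide is acetylated in the flask.

**Step 6**
Reactants: 1 but-2-yne-1,4-diol; 15 tert-butyldimethylsilyl chloride
Product: 16 4-[(tert-butyldimethylsilyl)oxy]but-2-yn-1-ol
Conditions: NaH (1 equiv), THF, 0 °C; then 15, rt
Reagents that add atoms: tert-butyldimethylsilyl chloride (CC(C)(C)[Si](C)(C)Cl)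
Why: Monosilylation of the sparingly soluble mono-sodium alkoxide of a symmetrical diol; no stereocentre is formed.

**Step 7**
Reactants: 16 4-[(tert-butyldimethylsilyl)oxy]but-2-yn-1-ol; 4 iodine
Product: 18 (2Z)-4-[(tert-butyldimethylsilyl)oxy]-3-iodobut-2-en-1-ol, via vinylalanate 17 (not isolated)
Conditions: NaAlH2(OCH2CH2OCH3)2, THF, 0 °C; then I2, −78 °C → 0 °C
Reagents that add atoms: iodine (II)
Why: The same directed trans-hydroalumination/iodination gives iodine cis to the CH2OH carbon (future C6), so the later C3–C4 bond ends cis to C6.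

**Step 8**
Reactants: 18 (2Z)-4-[(tert-butyldimethylsilyl)oxy]-3-iodobut-2-en-1-ol
Product: 19 (2Z)-4-[(tert-butyldimethylsilyl)oxy]-3-iodobut-2-enal
Conditions: MnO2, CH2Cl2, rt, dark
Reagents that add atoms: none
Why: Selective MnO2 oxidation of the primary allylic alcohol to the enal.

**Step 9**
Reactants: 19 (2Z)-4-[(tert-butyldimethylsilyl)oxy]-3-iodobut-2-enal; 20 vinylmagnesium bromide
Product: 21 (3S,4Z)-6-[(tert-butyldimethylsilyl)oxy]-5-iodohexa-1,4-dien-3-ol
Conditions: ZnCl2, 20, Et2O, 0 °C; 1,4-dioxane, filter; then 19, (2S)-3-exo-morpholinoisoborneol [(−)-MIB, 10 mol%], toluene, −30 °C; H2O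
Reagents that add atoms: vinylmagnesium bromide (C=C[Mg]Br)
Why: Amino-alcohol-catalysed enantioselective vinylzinc addition delivers vinyl to the Si face of the enal and gives the (S)-carbinol that becomes C6 (same spatial arrangement as 6R in the target).

**Step 10**
Reactants: 14 (1S,2Z)-1-[(4R)-2,2-dimethyl-1,3-dioxolan-4-yl]-2-{[(4-methoxybenzyl)oxy]methyl}penta-2,4-dien-1-yl acetate; 21 (3S,4Z)-6-[(tert-butyldimethylsilyl)oxy]-5-iodohexa-1,4-dien-3-ol
Product: 23 (1S,2Z,6E,8S)-6-{[(tert-butyldimethylsilyl)oxy]methyl}-1-[(4R)-2,2-dimethyl-1,3-dioxolan-4-yl]-8-hydroxy-2-{[(4-methoxybenzyl)oxy]methyl}deca-2,6,9-trien-1-yl acetate, via alkylborane 22 (not isolated)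
Conditions: 9-BBN, THF, 0 °C → rt; then aq. K3PO4, 21, PdCl2(dppf) ([1,1'-bis(diphenylphosphino)ferrocene]palladium dichloride, 5 mol%), AsPh3, DMF, rt
Reagents that add atoms: (3S,4Z)-6-[(tert-butyldimethylsilyl)oxy]-5-iodohexa-1,4-dien-3-ol (O[C@@H](C=C)/C=C(\I)CO[Si](C)(C)C(C)(C)C)
Why: 9-BBN adds only to the terminal alkene of the diene and the B-alkyl Suzuki–Miyaura coupling joins C3 to C4 with retention at the vinyl iodide; no stereocentre is touched.

**Step 11**
Reactants: 23 the C6 alcohol from step 10; 24 2-(bromomethyl)acrylic acid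
Product: 25 2-(bromomethyl)acrylate ester of 23 at the C6 hydroxyl
Conditions: DCC, DMAP (10 mol%), CH2Cl2, −20 °C → 0 °C
Reagents that add atoms: 2-(bromomethyl)acrylic acid (OC(=O)C(=C)CBr)
Why: Steglich esterification of the only free hydroxyl, with retention at C6.

**Step 12**
Reactants: 25 2-(bromomethyl)acrylate ester of 23
Product: 26 open-chain α-acetoxy aldehyde (C8 aldehyde; C9 S; C6 ester S)
Conditions: H5IO6 (1.5 equiv), EtOAc, 0 °C → rt
Reagents that add atoms: none
Why: Periodic acid hydrolyses the terminal acetonide and cleaves the diol in one pot, excising the glyceraldehyde stereocentre as the C8 aldehyde while C9 is untouched.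

**Step 13**
Reactants: 26 open-chain α-acetoxy aldehyde
Product: 29 macrocyclic 8α-alcohol (6β-H 7α-H 6,12-olide; 9α-OAc; 14-OPMB; 15-OTBS), via bromomethylbutenolide 27 (not isolated), via allylzinc bromide 28 (not isolated)
Conditions: second-generation Grubbs catalyst (5 mol%), CH2Cl2 (2 mM), 40 °C; then THF, sat. aq. NH4Cl, Zn dust, 0 °C → rt
Reagents that add atoms: none
Why: Proposed new method: ring-closing metathesis of the 2-(bromomethyl)acrylate onto the C7 vinyl group gives butenolide 27 (lactone ring), zinc inserts into the allylic C–Br bond and allylzinc 28 adds through C7 to the C8 aldehyde in a closed six-membered (Zimmerman–Traxler) transition state that closes the ten-membered ring; C7 is set trans to the C5 arm (attack on the butenolide face opposite that arm) and C8 as the 8α-alcohol because the ring-locked allylzinc (C6 trans to CH2Zn) places the C9 arm equatorial (7,8-anti) and the α-acetoxy group anti to the incoming carbon (Felkin–Anh), the two effects reinforcing each other; the closest known reactions are intermolecular zinc Barbier allylations with 3-(bromomethyl)furan-2(5H)-ones and intramolecular chromium- or zinc-mediated Barbier closures of ten-membered germacranolides.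

**Step 14**
Reactants: 29 macrocyclic 8α-alcohol; 30 (S)-2-methylbutanoic acid
Product: 32 macrocyclic 8β-(S)-2-methylbutanoate (9α-OAc; 14-OPMB; 15-OTBS), via diphenylphosphinite 31 (not isolated)
Conditions: Ph2PCl, Et3N, DMAP (cat.), THF, 0 °C; then 30, 2,6-dimethyl-1,4-benzoquinone, CH2Cl2, rt
Reagents that add atoms: (S)-2-methylbutanoic acid (CC[C@H](C)C(=O)O)
Why: Mukaiyama oxidation–reduction condensation: the carboxylate displaces the quinone-activated C8–O–P unit by SN2, so the ester is installed with inversion and C8 becomes 8β (S) as in the target.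

**Step 15**
Reactants: 32 macrocyclic 8β-(S)-2-methylbutanoate
Product: 33 C14 allylic alcohol (15-OTBS)
Conditions: DDQ, CH2Cl2/pH 7 buffer, 0 °C
Reagents that add atoms: none
Why: Oxidative cleavage of the PMB ether by DDQ; the silyl ether, esters and lactone are inert.

**Step 16**
Reactants: 33 C14 allylic alcohol
Product: 34 C14 enal (15-OTBS)
Conditions: MnO2, CH2Cl2, rt
Reagents that add atoms: none
Why: Allylic oxidation to the enal with retention of the C1=C10 geometry (CHO trans to C2).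

**Step 17**
Reactants: 34 C14 enal
Product: 35 target
Conditions: HF·pyridine, pyridine, THF, 0 °C → rt
Reagents that add atoms: none
Why: Buffered fluoride desilylation frees the C15 alcohol without touching the enal, the esters or the α-methylene lactone.

**Compound list**
1 | but-2-yne-1,4-diol | OCC#CCO | starting material
2 | 4-methoxybenzyl chloride | COc1ccc(CCl)cc1 | starting material
3 | 4-[(4-methoxybenzyl)oxy]but-2-yn-1-ol | OCC#CCOCc1ccc(OC)cc1 | intermediate
4 | iodine | II | starting material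
5 | sodium cyclic vinylalanate from 3 (Al bound to O1 and C3) | COCCO[Al-]1(OCCOC)OCC=C1COCc1ccc(OC)cc1.[Na+] | intermediate
6 | (2Z)-3-iodo-4-[(4-methoxybenzyl)oxy]but-2-en-1-ol | OC/C=C(\I)COCc1ccc(OC)cc1 | intermediate
7 | (2Z)-3-iodo-4-[(4-methoxybenzyl)oxy]but-2-enal | O=C/C=C(\I)COCc1ccc(OC)cc1 | intermediate
8 | methyltriphenylphosphonium bromide | C[P+](c1ccccc1)(c1ccccc1)c1ccccc1.[Br-] | starting material
9 | 1-({[(2Z)-2-iodopenta-2,4-dien-1-yl]oxy}methyl)-4-methoxybenzene | C=C/C=C(\I)COCc1ccc(OC)cc1 | intermediate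
10 | (4R)-2,2-dimethyl-1,3-dioxolane-4-carbaldehyde | O=C[C@H]1COC(C)(C)O1 | starting material
11 | acetic anhydride | CC(=O)OC(C)=O | starting material
12 | dienyllithium from 9 (Li in place of I, geometry retained) | C=C/C=C(\[Li])COCc1ccc(OC)cc1 | intermediate
13 | lithium alkoxide of the C9 carbinol (9S; 4R dioxolane) | C=C/C=C(/COCc1ccc(OC)cc1)[C@H](O[Li])[C@H]1COC(C)(C)O1 | intermediate
14 | (1S,2Z)-1-[(4R)-2,2-dimethyl-1,3-dioxolan-4-yl]-2-{[(4-methoxybenzyl)oxy]methyl}penta-2,4-dien-1-yl acetate | C=C/C=C(/COCc1ccc(OC)cc1)[C@H](OC(C)=O)[C@H]1COC(C)(C)O1 | intermediate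
15 | tert-butyldimethylsilyl chloride | CC(C)(C)[Si](C)(C)Cl | starting material
16 | 4-[(tert-butyldimethylsilyl)oxy]but-2-yn-1-ol | OCC#CCO[Si](C)(C)C(C)(C)C | intermediate
17 | sodium cyclic vinylalanate from 16 | COCCO[Al-]1(OCCOC)OCC=C1CO[Si](C)(C)C(C)(C)C.[Na+] | intermediate
18 | (2Z)-4-[(tert-butyldimethylsilyl)oxy]-3-iodobut-2-en-1-ol | OC/C=C(\I)CO[Si](C)(C)C(C)(C)C | intermediate
19 | (2Z)-4-[(tert-butyldimethylsilyl)oxy]-3-iodobut-2-enal | O=C/C=C(\I)CO[Si](C)(C)C(C)(C)C | intermediate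
20 | vinylmagnesium bromide | C=C[Mg]Br | starting material
21 | (3S,4Z)-6-[(tert-butyldimethylsilyl)oxy]-5-iodohexa-1,4-dien-3-ol | O[C@@H](C=C)/C=C(\I)CO[Si](C)(C)C(C)(C)C | intermediate
22 | B-alkyl-9-BBN from 14 (boron on C3) | B1(CC/C=C(/COCc2ccc(OC)cc2)[C@H](OC(C)=O)[C@H]2COC(C)(C)O2)C2CCCC1CCC2 | intermediate
23 | (1S,2Z,6E,8S)-6-{[(tert-butyldimethylsilyl)oxy]methyl}-1-[(4R)-2,2-dimethyl-1,3-dioxolan-4-yl]-8-hydroxy-2-{[(4-methoxybenzyl)oxy]methyl}deca-2,6,9-trien-1-yl acetate | O[C@@H](C=C)/C=C(/CO[Si](C)(C)C(C)(C)C)CC/C=C(/COCc1ccc(OC)cc1)[C@H](OC(C)=O)[C@H]1COC(C)(C)O1 | intermediate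
24 | 2-(bromomethyl)acrylic acid | OC(=O)C(=C)CBr | starting material
25 | 2-(bromomethyl)acrylate ester of 23 at the C6 hydroxyl (C6 S; C9 S) | C=C(CBr)C(=O)O[C@@H](C=C)/C=C(/CO[Si](C)(C)C(C)(C)C)CC/C=C(/COCc1ccc(OC)cc1)[C@H](OC(C)=O)[C@H]1COC(C)(C)O1 | intermediate
26 | open-chain α-acetoxy aldehyde (C8 aldehyde; C9 S; C6 ester S) | C=C(CBr)C(=O)O[C@@H](C=C)/C=C(/CO[Si](C)(C)C(C)(C)C)CC/C=C(/COCc1ccc(OC)cc1)[C@H](OC(C)=O)C=O | intermediate
27 | (5R)-3-(bromomethyl)furan-2(5H)-one carrying the C5–C9 chain with the C8 aldehyde | O=C1O[C@@H](C=C1CBr)/C=C(/CO[Si](C)(C)C(C)(C)C)CC/C=C(/COCc2ccc(OC)cc2)[C@H](OC(C)=O)C=O | intermediate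
28 | allylzinc bromide from 27 | O=C1O[C@@H](C=C1C[Zn]Br)/C=C(/CO[Si](C)(C)C(C)(C)C)CC/C=C(/COCc2ccc(OC)cc2)[C@H](OC(C)=O)C=O | intermediate
29 | macrocyclic 8α-alcohol: 6,12-olide with 6β-H and 7α-H, 8α-OH, 9α-OAc, 14-OPMB, 15-OTBS (CIP 6R,7R,8R,9S) | C=C1C(=O)O[C@@H]2/C=C(/CO[Si](C)(C)C(C)(C)C)CC/C=C(/COCc3ccc(OC)cc3)[C@H](OC(C)=O)[C@H](O)[C@@H]12 | intermediate
30 | (S)-2-methylbutanoic acid | CC[C@H](C)C(=O)O | starting material
31 | 8α-O-diphenylphosphinite of 29 | C=C1C(=O)O[C@@H]2/C=C(/CO[Si](C)(C)C(C)(C)C)CC/C=C(/COCc3ccc(OC)cc3)[C@H](OC(C)=O)[C@H](OP(c4ccccc4)c4ccccc4)[C@@H]12 | intermediate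
32 | macrocyclic diester: 8β-(S)-2-methylbutanoate, 9α-OAc, 14-OPMB, 15-OTBS (CIP 6R,7S,8S,9S) | C=C1C(=O)O[C@@H]2/C=C(/CO[Si](C)(C)C(C)(C)C)CC/C=C(/COCc3ccc(OC)cc3)[C@H](OC(C)=O)[C@@H](OC(=O)[C@@H](C)CC)[C@@H]12 | intermediate
33 | C14 allylic alcohol (15-OTBS) | C=C1C(=O)O[C@@H]2/C=C(/CO[Si](C)(C)C(C)(C)C)CC/C=C(/CO)[C@H](OC(C)=O)[C@@H](OC(=O)[C@@H](C)CC)[C@@H]12 | intermediate
34 | C14 enal (15-OTBS) | C=C1C(=O)O[C@@H]2/C=C(/CO[Si](C)(C)C(C)(C)C)CC/C=C(/C=O)[C@H](OC(C)=O)[C@@H](OC(=O)[C@@H](C)CC)[C@@H]12 | intermediate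
35 | 9α-acetoxy-15-hydroxy-8β-[(2S)-2-methylbutanoyloxy]-14-oxogermacra-1(10),4,11(13)-trien-6α,12-olide (both ring alkenes ring-cis) | C=C1C(=O)O[C@@H]2/C=C(/CO)CC/C=C(/C=O)[C@H](OC(C)=O)[C@@H](OC(=O)[C@@H](C)CC)[C@@H]12 | target

**Totals**
Total steps: 17. Longest linear sequence: 13 steps (1–5, then 10–17).

**Steps most likely to fail**

Step 13. The tether may not reach the face of C7 opposite the C5 arm, oligomers may form, or C8 selectivity may be low in the macrocyclic transition state. Fallback, setting out from 14 and 21 and returning at 29: esterify 21 with 24 (DCC) to vinyl iodide ester F1 and close it by metathesis to iodoalkenyl bromomethylbutenolide F2. Cleave 14 with H5IO6 to dienyl aldehyde F3. Couple F2 and F3 intermolecularly with zinc in aqueous NH4Cl/THF to the open trans-lactone 8α-alcohol F4. Then close the ten-membered ring at C3–C4 by 9-BBN hydroboration of the terminal alkene and intramolecular B-alkyl Suzuki coupling at high dilution, which gives 29.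

Step 14. The hindered C8 centre may eliminate, or the neighbouring C9 acetate may participate and give retention. Fallback, setting out from 29 and returning at 32: Dess–Martin oxidation to the C8 ketone F5, Felkin–Anh reduction with NaBH4/CeCl3 at −78 °C (hydride anti to the C9 acetoxy group) to the 8β-alcohol F6, then Yamaguchi esterification with 30 to give 32 with retention.

Step 5. Felkin selectivity of an alkenyllithium with this aldehyde is only moderate. Fallback, setting out from 9 and 10 and returning at 14: run the addition without the anhydride quench and isolate the carbinol epimer mixture F7, oxidise it (Dess–Martin periodinane) to the dienone F8, reduce under chelation control with Zn(BH4)2 to the single anti (9S) alcohol F9, and acetylate (Ac2O, pyridine) to 14.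

**Further compounds**
F1 | step 13 | (3S,4Z)-6-[(tert-butyldimethylsilyl)oxy]-5-iodohexa-1,4-dien-3-yl 2-(bromomethyl)acrylate | C=C(CBr)C(=O)O[C@@H](C=C)/C=C(\I)CO[Si](C)(C)C(C)(C)C
F2 | step 13 | (5S)-3-(bromomethyl)-5-[(1Z)-3-[(tert-butyldimethylsilyl)oxy]-2-iodoprop-1-en-1-yl]furan-2(5H)-one | O=C1O[C@@H](C=C1CBr)/C=C(\I)CO[Si](C)(C)C(C)(C)C
F3 | step 13 | (2S,3Z)-3-{[(4-methoxybenzyl)oxy]methyl}-1-oxohexa-3,5-dien-2-yl acetate | C=C/C=C(/COCc1ccc(OC)cc1)[C@H](OC(C)=O)C=O
F4 | step 13 | open trans-lactone 8α-alcohol (6,12-olide; 9α-OAc; vinyl iodide at C4; terminal C2=C3 alkene; no C3–C4 bond) | C=C1C(=O)O[C@H](/C=C(\I)CO[Si](C)(C)C(C)(C)C)[C@H]1[C@@H](O)[C@@H](OC(C)=O)/C(COCc1ccc(OC)cc1)=C\C=C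
F5 | step 14 | 8-oxo macrocycle (9α-OAc; 14-OPMB; 15-OTBS) | C=C1C(=O)O[C@@H]2/C=C(/CO[Si](C)(C)C(C)(C)C)CC/C=C(/COCc3ccc(OC)cc3)[C@H](OC(C)=O)C(=O)[C@@H]12
F6 | step 14 | macrocyclic 8β-alcohol (9α-OAc; 14-OPMB; 15-OTBS) | C=C1C(=O)O[C@@H]2/C=C(/CO[Si](C)(C)C(C)(C)C)CC/C=C(/COCc3ccc(OC)cc3)[C@H](OC(C)=O)[C@@H](O)[C@@H]12
F7 | step 5 | (2Z)-1-[(4R)-2,2-dimethyl-1,3-dioxolan-4-yl]-2-{[(4-methoxybenzyl)oxy]methyl}penta-2,4-dien-1-ol, mixture of C1 epimers | C=C/C=C(/COCc1ccc(OC)cc1)C(O)[C@H]1COC(C)(C)O1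
F8 | step 5 | (2Z)-1-[(4R)-2,2-dimethyl-1,3-dioxolan-4-yl]-2-{[(4-methoxybenzyl)oxy]methyl}penta-2,4-dien-1-one | C=C/C=C(/COCc1ccc(OC)cc1)C(=O)[C@H]1COC(C)(C)O1
F9 | step 5 | (1S,2Z)-1-[(4R)-2,2-dimethyl-1,3-dioxolan-4-yl]-2-{[(4-methoxybenzyl)oxy]methyl}penta-2,4-dien-1-ol | C=C/C=C(/COCc1ccc(OC)cc1)[C@H](O)[C@H]1COC(C)(C)O1
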